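Amounts first: every flask is charged with both substrates at 0.25 M each, with reagent and small loadings of free catalyst and racemization catalyst.

| setting | delta | beta | epsilon | blue | ochre | amber | grey | violet |
|---|---|---|---|---|---|---|---|---|
| left-handed substrate | 0.25 M | 0.25 M | 0.25 M | 0.25 M | 0.25 M | 0.25 M | 0.25 M | 0.25 M |
| right-handed substrate | 0.25 M | 0.25 M | 0.25 M | 0.25 M | 0.25 M | 0.25 M | 0.25 M | 0.25 M |
| reagent | 4 equiv | 4 equiv | 4 equiv | 4.00 equiv | 6.00 equiv | 6.00 equiv | 1.30 equiv | 8.00 equiv |
| free catalyst | 0.22 mol% | 4.5 mol% | 1.7 mol% | 1.7 mol% | 6 mol% | 0.4 mol% | 1.7 mol% | 2.5 mol% |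
| racemization catalyst | 0.97 mol% | 0.97 mol% | 0.87 mol% | 0.97 mol% | 0.97 mol% | 0.97 mol% | 1.5 mol% | 0.5 mol% |
| remark | run made earlier | run made earlier | run made earlier |  |  |  |  |  |
| time |  |  |  | 50 h | 50 h | 50 h | 50 h | 50 h |

| run | time / h | left-handed product / % |
|---|---|---|
| delta | 3.00 | 1.8 |
| delta | 5.00 | 3.9 |
| delta | 8.00 | 4.4 |
| delta | 12.0 | 5.9 |
| delta | 20.0 | 7.3 |
| delta | 40.0 | 10.7 |
| beta | 6.00 | 44.1 |
| beta | 12.0 | 58.3 |
| beta | 20.0 | 67.0 |
| beta | 25.0 | 71.4 |
| beta | 30.0 | 73.5 |
| beta | 40.0 | 76.6 |
| epsilon | 3.00 | 14.0 |
| epsilon | 5.00 | 21.2 |
| epsilon | 10.0 | 30.7 |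
| epsilon | 20.0 | 41.5 |
| epsilon | 40.0 | 48.9 |

(readings scatter by 0.5 percentage points)

- free catalyst is single-handed; left-handed substrate and right-handed substrate are mirror images of each other, charged as a racemate, each of them at the stated concentration
- reactions considered so far: reagent + free catalyst + left-handed substrate -> free catalyst + left-handed product; reagent + free catalyst + right-handed substrate -> free catalyst + right-handed product; left-handed substrate + racemization catalyst <-> right-handed substrate + racemization catalyst; 2 reagent -> homo dimer

- the flasks put in order of amount of left-handed product, in percent of the left-handed substrate and right-handed substrate together charged, best first, at 50 h (blue / ochre / amber / grey / violet)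
- the amount of left-handed product, in percent of the left-handed substrate and right-handed substrate together charged of the flask you put first, at 50 h
- the amount of left-handed product, in percent of the left-handed substrate and right-handed substrate together charged of the flask you put last, at 50 h

Beta reads 76.6% left-handed product, more than the 50.0% that the left-handed charge supplies, so right-handed substrate reaches that product by racemization. The two substrates are therefore reckoned as one pool. The catalyst yield Y is the natural logarithm of the pool fraction not turned into left-handed product, sign reversed, divided by the free-catalyst loading. As a reading, Y is 51.4 in delta and 32.3 in beta, both at 40.0 h and 4 equiv, so it reads lower in beta, the run with more free catalyst, than in delta.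

Among the flasks asked about, free catalyst is highest in ochre and lowest in amber. This text's own estimate takes Y from the run nearest in loading. Beta's Y gives ochre 85.6%, and delta's Y gives amber 18.6%.

The forecast is ochre > violet > blue > grey > amber, with 82% on top and 22% at the bottom, ochre being called “racemization-limited”. Both its numbers differ from this estimate.

The flasks give ochre > violet > blue > grey > amber, with 89.6% in ochre and 21.8% in amber.

    reagent + free catalyst + left-handed substrate → free catalyst + left-handed product (k = 0.00920 L² mol⁻² s⁻¹)
    reagent + free catalyst + right-handed substrate → free catalyst + right-handed product (k = 3.00 × 10⁻⁴ L² mol⁻² s⁻¹)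
    left-handed substrate + racemization catalyst ⇌ right-handed substrate + racemization catalyst, rate k3*[racemization catalyst]*[left-handed substrate] forward; the back reaction follows from the equilibrium constant (k = 0.0420 L mol⁻¹ s⁻¹)
    2 reagent → homo dimer (k = 2.20 × 10⁻⁵ L mol⁻¹ s⁻¹)

Amber's Y is 61.6 and ochre's is 37.8. These are 1.20 and 1.17 times the values of delta and beta; each flask differs from its run in free catalyst as well as in reagent, 6.00 equiv against 4 equiv, and in time, 50 h against 40.0 h. The neighbouring flask is amber with 1 mol% free catalyst, its reagent and time unchanged. Amber's Y gives it 46.0%. That flask holds 43.0% left-handed product at 50.0 h, less than the reckoning.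

(The earlier runs and the new flask come from a simulation with made-up constants; scatter was added.)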